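**Retrosynthetic overview**
- Numbering: C1 is the tertiary carbinol carbon (it carries C7), C2 the acetoxy carbon, C3 a benzoyloxy carbon, C4=C5 the alkene, C6 the other benzoyloxy carbon. The ester pattern of 23 goes back to the C1/C2-acetonide triol 20, and 20 to acid 17 (C7 = CO2H, C3–OPMB, C6–Bpin).
- Feature: in the cyclohexene ring of 17 the path C7(=O)OH–C1(O)–C6–C5=C4 is a γ,δ-unsaturated α-alkoxy acid, a Claisen retron. Opening C1–C6 and tying C4 to the carboxyl oxygen gives δ-lactone 14 with an (E)-C5=C6–B side chain.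
- 14 is a D-manno-hept-6-enono-1,5-lactone (sugar C1 to C7 = C7, C1, C2, C3, C4, C5, C6). C2 and C3 come unchanged from D-mannose, and sugar C5 (= C4) is spent in relaying chirality to C1 and C6.
- 14 comes from 6-aldehyde 9 and dichloromethylboronate 10 by (E)-selective olefination. 9 comes from D-mannose 1 through the allyl glycoside, the 2,3-acetonide and the 4-O-PMB ether (from 6).
- Ring order: pyranose ring (step 1), dioxolane (step 2), then the pyranone ring is traded for the cyclohexene ring in step 10. No other ring is made.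

Key step: step 10

Assumption: lactol 13 is handled as an anomeric mixture. Its SMILES leaves that centre open because step 9 removes it.

**Step 1**
Reactants: 1 D-mannose
Product: 2 allyl α-D-mannopyranoside
Conditions: allyl alcohol (solvent), TsOH·H2O (cat.), 90 °C
Reagents that add atoms: allyl alcohol, C=CCO
Why: Fischer glycosidation under thermodynamic control, in which the anomeric effect and the axial O2 of mannose favour the α-pyranoside and the four carbinol centres of 1 are untouched.

**Step 2**
Reactants: 2 allyl α-D-mannopyranoside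
Product: 4 allyl 2,3-O-isopropylidene-α-D-mannopyranoside, via bis-acetonide 3 (not isolated)
Conditions: Me2C(OMe)2, TsOH·H2O (cat.), acetone, rt; then H2O, rt
Reagents that add atoms: 2,2-dimethoxypropane, COC(C)(C)OC
Why: Acid-catalysed transacetalisation gives the bis-acetonide, whose 4,6-dioxane acetal hydrolyses much faster than the cis-fused 2,3-dioxolane, so added water should stop at the mono-acetonide.

**Step 3**
Reactants: 4 allyl 2,3-O-isopropylidene-α-D-mannopyranoside
Product: 5 allyl 6-O-(tert-butyldiphenylsilyl)-2,3-O-isopropylidene-α-D-mannopyranoside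
Conditions: t-BuPh2SiCl, imidazole, DMF, 0 °C
Reagents that add atoms: tert-butyldiphenylsilyl chloride, CC(C)(C)[Si](Cl)(c1ccccc1)c1ccccc1
Why: Imidazole-promoted silyl ether formation, in which the bulky chloride takes the primary O6 hydroxyl and leaves the hindered secondary O4 hydroxyl free.

**Step 4**
Reactants: 5 allyl 6-O-(tert-butyldiphenylsilyl)-2,3-O-isopropylidene-α-D-mannopyranoside; 6 4-methoxybenzyl chloride
Product: 7 allyl 6-O-(tert-butyldiphenylsilyl)-2,3-O-isopropylidene-4-O-(4-methoxybenzyl)-α-D-mannopyranoside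
Conditions: NaH, 6, Bu4NI (cat.), DMF, 0 °C to rt
Reagents that add atoms: 4-methoxybenzyl chloride (6), COc1ccc(CCl)cc1
Why: Williamson ether synthesis on the only free hydroxyl; the tert-butyldiphenylsilyl group resists base-induced O6 to O4 migration, and allyl ether and acetonide are inert to NaH.

**Step 5**
Reactants: 7 allyl 6-O-(tert-butyldiphenylsilyl)-2,3-O-isopropylidene-4-O-(4-methoxybenzyl)-α-D-mannopyranoside
Product: 8 allyl 2,3-O-isopropylidene-4-O-(4-methoxybenzyl)-α-D-mannopyranoside
Conditions: Bu4NF, THF, rt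
Reagents that add atoms: none
Why: Fluoride-driven desilylation frees O6 alone, because all other groups are ethers or acetals that fluoride does not touch.

**Step 6**
Reactants: 8 allyl 2,3-O-isopropylidene-4-O-(4-methoxybenzyl)-α-D-mannopyranoside
Product: 9 allyl 2,3-O-isopropylidene-4-O-(4-methoxybenzyl)-α-D-manno-hexodialdo-1,5-pyranoside
Conditions: Dess–Martin periodinane, NaHCO3, CH2Cl2, 0 °C to rt
Reagents that add atoms: none
Why: Dess–Martin oxidation stops at the aldehyde, and its near-neutral medium should avoid epimerisation at sugar C5 and β-elimination of the 4-O-PMB group.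

**Step 7**
Reactants: 9 allyl 2,3-O-isopropylidene-4-O-(4-methoxybenzyl)-α-D-manno-hexodialdo-1,5-pyranoside; 10 2-(dichloromethyl)-4,4,5,5-tetramethyl-1,3,2-dioxaborolane
Product: 11 allyl (E)-6,7-dideoxy-2,3-O-isopropylidene-4-O-(4-methoxybenzyl)-7-(4,4,5,5-tetramethyl-1,3,2-dioxaborolan-2-yl)-α-D-manno-hept-6-enopyranoside
Conditions: 10, CrCl2, LiI, THF, rt
Reagents that add atoms: 2-(dichloromethyl)-4,4,5,5-tetramethyl-1,3,2-dioxaborolane (10), ClC(Cl)B1OC(C)(C)C(C)(C)O1
Why: Takai–Utimoto boryl olefination, in which the geminal dichromium reagent adds to the aldehyde and eliminates from the less crowded adduct to give the (E)-alkenylboronate under non-basic conditions that acetals, ethers and the allyl group tolerate.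

**Step 8**
Reactants: 11 allyl (E)-6,7-dideoxy-2,3-O-isopropylidene-4-O-(4-methoxybenzyl)-7-(pinacolboryl)-α-D-manno-hept-6-enopyranoside
Product: 13 (E)-6,7-dideoxy-2,3-O-isopropylidene-4-O-(4-methoxybenzyl)-7-(pinacolboryl)-D-manno-hept-6-enopyranose, via prop-1-enyl glycoside 12 (not isolated)
Conditions: [Ir(cod)(PMePh2)2]PF6 (cat., activated by H2, then degassed), THF, rt; then I2, NaHCO3, THF/H2O, 0 °C
Reagents that add atoms: none
Why: Transition-metal-catalysed allyl ether isomerisation moves only the terminal double bond, and iodine then takes the electron-rich enol ether 12 far faster than the electron-poor alkenylboronate, so hydrolysis should free the anomeric hydroxyl without harm to acetonide, PMB ether or C–B bond.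

**Step 9**
Reactants: 13 (E)-6,7-dideoxy-2,3-O-isopropylidene-4-O-(4-methoxybenzyl)-7-(pinacolboryl)-D-manno-hept-6-enopyranose
Product: 14 (E)-6,7-dideoxy-2,3-O-isopropylidene-4-O-(4-methoxybenzyl)-7-(pinacolboryl)-D-manno-hept-6-enono-1,5-lactone
Conditions: Dess–Martin periodinane, NaHCO3, CH2Cl2, rt
Reagents that add atoms: none
Why: Dess–Martin oxidation of a lactol to the lactone; with O4 blocked only the 1,5-ring can form, and the reagent does not oxidise the C–B bond.

**Step 10**
Reactants: 14 (E)-6,7-dideoxy-2,3-O-isopropylidene-4-O-(4-methoxybenzyl)-7-(pinacolboryl)-D-manno-hept-6-enono-1,5-lactone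
Product: 17 cyclohexene acid (C1/C2 acetonide; C3 PMB ether; C6 pinacolboronate; C7 = CO2H; O1 and O2 on one ring face; O3, boron and C7 on the other), via silyl ketene acetal 15 (not isolated), via trimethylsilyl ester 16 (not isolated)
Conditions: Me3SiCl, THF, −78 °C, LiN(SiMe3)2 added slowly, −78 to 0 °C; solvent changed to toluene, 100 °C; then aq. citric acid, THF, rt
Reagents that add atoms: chlorotrimethylsilane, C[Si](C)(C)Cl (its silyl group is carried by 15 and 16 and leaves again on work-up)
Why: LiN(SiMe3)2 removes the proton on C1 (sugar C2) while Me3SiCl is already present, so the lactone enolate is trapped at once as the endocyclic C1=C7 ketene acetal 15; in it the C2–O bond of the cis-fused dioxolane lies near the enolate plane and overlaps poorly with the π system, which holds back β-elimination. On heating, 15 undergoes an Ireland–Claisen [3,3]-sigmatropic rearrangement, the reaction type known for silyl ketene acetals of 6-alkenyl δ-lactones: C1–C6 forms, the lactone C4–O bond breaks and C4=C5 appears. The cyclohexene ring closes in this one concerted, suprafacial-suprafacial event through a boat-shaped, bicyclo[2.2.2]octane-like transition state, the only one that a ketene acetal and an alkene held on the same six-membered ring can reach, and the pyranone ring is given up at the same time. C1 is controlled by the tether, since the alkenyl group stands on the lactone face fixed by sugar C5 and C6 can reach only that face of C1, which puts C7 trans to O2 and cis to O3, an outcome opposite to the steric bias of an untethered dioxolane enolate. C6 is controlled by the (E) geometry of the alkenylboronate together with the s-cis C3–C4–C5=C6 arrangement that a ring C4=C5 bond demands, which places boron cis to C7. The step needs O-silylation and rearrangement to outrun elimination, attack of the amide at boron and 1,3-borotropic shift, which the internal quench, the electron-rich tetrasubstituted ketene acetal and the configurationally stable pinacol allylboronate should secure, and dilute citric acid then frees acid 17 from silyl ester 16.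

**Step 11**
Reactants: 17 cyclohexene acid with C6 pinacolboronate
Product: 18 C6-hydroxy acid (C1/C2 acetonide; C3 PMB ether; C6–OH cis to C7)
Conditions: 30% aq. H2O2, NaH2PO4/Na2HPO4 buffer (pH 7), THF, 0 °C to rt
Reagents that add atoms: hydrogen peroxide, OO
Why: Oxidation of an organoboronate by hydroperoxide, in which C6 migrates from boron to oxygen with retention, so the hydroxyl takes the place of boron cis to C7 and the alkene does not shift.

**Step 12**
Reactants: 18 C6-hydroxy acid
Product: 19 C6,C7-diol (C1/C2 acetonide; C3 PMB ether)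
Conditions: LiAlH4, THF, 0 °C to reflux; aqueous work-up
Reagents that add atoms: none
Why: LiAlH4 reduction of a carboxylic acid to the primary alcohol; alkene, acetonide and PMB ether are inert, and the transient aldehyde is reduced faster than it could cleave by retro-aldol reaction.

**Step 13**
Reactants: 19 C6,C7-diol
Product: 20 C3,C6,C7-triol (C1/C2 acetonide)
Conditions: DDQ, CH2Cl2/aq. NaH2PO4/Na2HPO4 buffer (pH 7) 10:1, 0 °C
Reagents that add atoms: none
Why: Oxidative PMB cleavage by DDQ through the benzylic oxocarbenium ion, which water captures; the wet buffered medium and low temperature favour this over oxidation of the unactivated allylic alcohol.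

**Step 14**
Reactants: 20 C3,C6,C7-triol
Product: 21 C3,C6,C7-tribenzoate (C1/C2 acetonide)
Conditions: BzCl, pyridine, DMAP (cat.), 0 °C to rt
Reagents that add atoms: benzoyl chloride, O=C(Cl)c1ccccc1
Why: DMAP-catalysed acylation esterifies all three free hydroxyls while O1 and O2 stay masked in the acetonide.

**Step 15**
Reactants: 21 C3,C6,C7-tribenzoate
Product: 22 C1,C2-diol tribenzoate
Conditions: CF3CO2H/H2O (4:1), CH2Cl2, 0 °C to rt
Reagents that add atoms: none
Why: Acid-catalysed acetal hydrolysis; benzoates withstand aqueous acid, and acyl migration, which is base-promoted, should be slow at low pH.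

**Step 16**
Reactants: 22 C1,C2-diol tribenzoate
Product: 23 (1R,2S,3R,6S)-2-acetoxy-3,6-bis(benzoyloxy)-1-(benzoyloxymethyl)cyclohex-4-en-1-ol (route numbering), the target
Conditions: Ac2O, pyridine, 0 °C to rt
Reagents that add atoms: acetic anhydride, CC(=O)OC(C)=O
Why: Chemoselective acylation, in which the secondary C2 hydroxyl is esterified while the tertiary C1 hydroxyl, crowded by three substituted carbons, should not react without DMAP.

**Compound list**
1 | D-mannose | O=C[C@@H](O)[C@@H](O)[C@H](O)[C@H](O)CO | starting material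
2 | allyl α-D-mannopyranoside | C=CCO[C@H]1O[C@H](CO)[C@@H](O)[C@H](O)[C@@H]1O | intermediate
3 | allyl 2,3:4,6-di-O-isopropylidene-α-D-mannopyranoside (not isolated, step 2) | C=CCO[C@H]1O[C@@H]3COC(C)(C)O[C@H]3[C@@H]2OC(C)(C)O[C@H]12 | intermediate
4 | allyl 2,3-O-isopropylidene-α-D-mannopyranoside | C=CCO[C@H]1O[C@H](CO)[C@@H](O)[C@@H]2OC(C)(C)O[C@H]12 | intermediate
5 | allyl 6-O-(tert-butyldiphenylsilyl)-2,3-O-isopropylidene-α-D-mannopyranoside | C=CCO[C@H]1O[C@H](CO[Si](c2ccccc2)(c2ccccc2)C(C)(C)C)[C@@H](O)[C@@H]2OC(C)(C)O[C@H]12 | intermediate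
6 | 4-methoxybenzyl chloride | COc1ccc(CCl)cc1 | starting material
7 | allyl 6-O-(tert-butyldiphenylsilyl)-2,3-O-isopropylidene-4-O-(4-methoxybenzyl)-α-D-mannopyranoside | C=CCO[C@H]1O[C@H](CO[Si](c2ccccc2)(c2ccccc2)C(C)(C)C)[C@@H](OCc2ccc(OC)cc2)[C@@H]2OC(C)(C)O[C@H]12 | intermediate
8 | allyl 2,3-O-isopropylidene-4-O-(4-methoxybenzyl)-α-D-mannopyranoside | C=CCO[C@H]1O[C@H](CO)[C@@H](OCc2ccc(OC)cc2)[C@@H]2OC(C)(C)O[C@H]12 | intermediate
9 | allyl 2,3-O-isopropylidene-4-O-(4-methoxybenzyl)-α-D-manno-hexodialdo-1,5-pyranoside | C=CCO[C@H]1O[C@H](C=O)[C@@H](OCc2ccc(OC)cc2)[C@@H]2OC(C)(C)O[C@H]12 | intermediate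
10 | 2-(dichloromethyl)-4,4,5,5-tetramethyl-1,3,2-dioxaborolane | ClC(Cl)B1OC(C)(C)C(C)(C)O1 | starting material
11 | allyl (E)-6,7-dideoxy-2,3-O-isopropylidene-4-O-(4-methoxybenzyl)-7-(pinacolboryl)-α-D-manno-hept-6-enopyranoside | C=CCO[C@H]1O[C@H](/C=C/B2OC(C)(C)C(C)(C)O2)[C@@H](OCc2ccc(OC)cc2)[C@@H]2OC(C)(C)O[C@H]12 | intermediate
12 | (E)-prop-1-enyl glycoside corresponding to 11 (not isolated, step 8) | C/C=C/O[C@H]1O[C@H](/C=C/B2OC(C)(C)C(C)(C)O2)[C@@H](OCc2ccc(OC)cc2)[C@@H]2OC(C)(C)O[C@H]12 | intermediate
13 | (E)-6,7-dideoxy-2,3-O-isopropylidene-4-O-(4-methoxybenzyl)-7-(pinacolboryl)-D-manno-hept-6-enopyranose (anomeric mixture) | OC1O[C@H](/C=C/B2OC(C)(C)C(C)(C)O2)[C@@H](OCc2ccc(OC)cc2)[C@@H]2OC(C)(C)O[C@H]12 | intermediate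
14 | (E)-6,7-dideoxy-2,3-O-isopropylidene-4-O-(4-methoxybenzyl)-7-(pinacolboryl)-D-manno-hept-6-enono-1,5-lactone | O=C1O[C@H](/C=C/B2OC(C)(C)C(C)(C)O2)[C@@H](OCc2ccc(OC)cc2)[C@@H]2OC(C)(C)O[C@H]12 | intermediate
15 | trimethylsilyl ketene acetal of 14, endocyclic C1=C7 (not isolated, step 10) | C[Si](C)(C)OC1=C2OC(C)(C)O[C@H]2[C@H](OCc2ccc(OC)cc2)[C@@H](/C=C/B2OC(C)(C)C(C)(C)O2)O1 | intermediate
16 | trimethylsilyl ester of 17 (not isolated, step 10) | CC1(C)O[C@H]2[C@H](OCc3ccc(OC)cc3)C=C[C@H](B3OC(C)(C)C(C)(C)O3)[C@@]2(C(=O)O[Si](C)(C)C)O1 | intermediate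
17 | cyclohexene acid: C1/C2 acetonide, C3 PMB ether, C6 pinacolboronate, C7 = CO2H | CC1(C)O[C@H]2[C@H](OCc3ccc(OC)cc3)C=C[C@H](B3OC(C)(C)C(C)(C)O3)[C@@]2(C(=O)O)O1 | intermediate
18 | C6-hydroxy acid: C1/C2 acetonide, C3 PMB ether | CC1(C)O[C@H]2[C@H](OCc3ccc(OC)cc3)C=C[C@H](O)[C@@]2(C(=O)O)O1 | intermediate
19 | C6,C7-diol: C1/C2 acetonide, C3 PMB ether | CC1(C)O[C@H]2[C@H](OCc3ccc(OC)cc3)C=C[C@H](O)[C@@]2(CO)O1 | intermediate
20 | C3,C6,C7-triol: C1/C2 acetonide | CC1(C)O[C@H]2[C@H](O)C=C[C@H](O)[C@@]2(CO)O1 | intermediate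
21 | C3,C6,C7-tribenzoate: C1/C2 acetonide | CC1(C)O[C@H]2[C@H](OC(=O)c3ccccc3)C=C[C@H](OC(=O)c3ccccc3)[C@@]2(COC(=O)c3ccccc3)O1 | intermediate
22 | C1,C2-diol with C3, C6 and C7 benzoates | O[C@H]1[C@H](OC(=O)c2ccccc2)C=C[C@H](OC(=O)c2ccccc2)[C@]1(O)COC(=O)c1ccccc1 | intermediate
23 | CNP0148821.1, (1R,2S,3R,6S)-2-acetoxy-3,6-bis(benzoyloxy)-1-(benzoyloxymethyl)cyclohex-4-en-1-ol | CC(=O)O[C@H]1[C@H](OC(=O)c2ccccc2)C=C[C@H](OC(=O)c2ccccc2)[C@]1(O)COC(=O)c1ccccc1 | target

Total step count: 16
Longest linear sequence: 16 steps (1 to 23)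

**Steps most likely to fail**

**Step 10.**
- Risk: the C2 oxygen may β-eliminate from the lactone enolate before silylation. The amide base may complex with boron. The boat transition state may lie too high, because the alkenyl group must swing into a flagpole position, so the ketene acetal could decay first.
- Fallback: it sets out from alcohol 8 and comes back at diol 19. It replaces the rearrangement by aldol branching, carbonyl addition and ring-closing metathesis.
  - I2, PPh3 and imidazole should turn 8 into allyl 6-deoxy-6-iodo-2,3-O-isopropylidene-4-O-(4-methoxybenzyl)-α-D-mannopyranoside F1.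
  - Zn in aqueous THF (Bernet–Vasella fragmentation) expels the allyloxy group and should give 5,6-dideoxy-2,3-O-isopropylidene-4-O-(4-methoxybenzyl)-D-lyxo-hex-5-enose F2.
  - A crossed aldol reaction with aqueous formaldehyde and K2CO3 places the hydroxymethyl group (C7) on the dioxolane face away from the C3 side chain. That is the C1 configuration of the target, and the product is the 2-C-hydroxymethyl aldehyde F3.
  - CH2=CHMgBr adds to the aldehyde to give the acyclic diene diol F4, whose C6 epimers would have to be separated.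
  - The second-generation Grubbs catalyst RuCl2(=CHPh)(PCy3)(SIMes) then closes C4=C5 to give 19.

**Step 8.**
- Risk: chemoselectivity may be lost, either by iridium hydride migration of the internal C=C bond or by iodine attack at the alkenylboronate during enol ether hydrolysis.
- Fallback: it sets out from 7 and comes back at lactone 14. The anomeric centre is unmasked and oxidised before boron is brought in.
  - The same iridium isomerisation of 7 gives the prop-1-enyl glycoside F5.
  - I2, NaHCO3 and water give the 6-O-silyl lactol F6.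
  - Dess–Martin oxidation gives the 6-O-silyl 1,5-lactone F7.
  - HF·pyridine gives the 6-hydroxy lactone F8.
  - Dess–Martin oxidation gives the 6-aldehydo lactone F9.
  - Olefination of F9 by 10, CrCl2 and LiI gives 14.

**Step 7.**
- Risk: the PMB-oxy group may β-eliminate, or the aldehyde may epimerise at sugar C5 in the Lewis-acidic chromium medium. The (E) selectivity may also erode, which would be carried into the C6 configuration.
- Fallback: it sets out from aldehyde 9 and comes back at 11. The C–B bond is made by syn hydroboration of an alkyne, so the mechanism of addition fixes the (E) geometry.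
  - Dimethyl (1-diazo-2-oxopropyl)phosphonate, K2CO3 and MeOH (Ohira–Bestmann homologation) give the hept-6-ynopyranoside F10.
  - Pinacolborane (1.05 equiv) with Cp2ZrHCl (cat.) should add to the terminal alkyne faster than to the allyl group and give 11.

**Further compounds**
F1 | step 10 | allyl 6-deoxy-6-iodo-2,3-O-isopropylidene-4-O-(4-methoxybenzyl)-α-D-mannopyranoside | C=CCO[C@H]1O[C@H](CI)[C@@H](OCc2ccc(OC)cc2)[C@@H]2OC(C)(C)O[C@H]12
F2 | step 10 | 5,6-dideoxy-2,3-O-isopropylidene-4-O-(4-methoxybenzyl)-D-lyxo-hex-5-enose | O=C[C@H]1OC(C)(C)O[C@H]1[C@H](OCc1ccc(OC)cc1)C=C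
F3 | step 10 | 2-C-hydroxymethyl aldehyde (hydroxymethyl in place of H2 of F2) | O=C[C@@]1(CO)OC(C)(C)O[C@H]1[C@H](OCc1ccc(OC)cc1)C=C
F4 | step 10 | acyclic diene diol CH2=CH–C6H(OH)–C1(O)(CH2OH)–C2H(O)–C3H(OPMB)–CH=CH2, C1/C2 acetonide | C=C[C@H](O)[C@@]1(CO)OC(C)(C)O[C@H]1[C@H](OCc1ccc(OC)cc1)C=C
F5 | step 8 | (E)-prop-1-enyl 6-O-(tert-butyldiphenylsilyl)-2,3-O-isopropylidene-4-O-(4-methoxybenzyl)-α-D-mannopyranoside | C/C=C/O[C@H]1O[C@H](CO[Si](c2ccccc2)(c2ccccc2)C(C)(C)C)[C@@H](OCc2ccc(OC)cc2)[C@@H]2OC(C)(C)O[C@H]12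
F6 | step 8 | 6-O-(tert-butyldiphenylsilyl)-2,3-O-isopropylidene-4-O-(4-methoxybenzyl)-D-mannopyranose | OC1O[C@H](CO[Si](c2ccccc2)(c2ccccc2)C(C)(C)C)[C@@H](OCc2ccc(OC)cc2)[C@@H]2OC(C)(C)O[C@H]12
F7 | step 8 | 6-O-(tert-butyldiphenylsilyl)-2,3-O-isopropylidene-4-O-(4-methoxybenzyl)-D-mannono-1,5-lactone | O=C1O[C@H](CO[Si](c2ccccc2)(c2ccccc2)C(C)(C)C)[C@@H](OCc2ccc(OC)cc2)[C@@H]2OC(C)(C)O[C@H]12
F8 | step 8 | 2,3-O-isopropylidene-4-O-(4-methoxybenzyl)-D-mannono-1,5-lactone | O=C1O[C@H](CO)[C@@H](OCc2ccc(OC)cc2)[C@@H]2OC(C)(C)O[C@H]12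
F9 | step 8 | 6-aldehydo-2,3-O-isopropylidene-4-O-(4-methoxybenzyl)-D-mannono-1,5-lactone | O=C1O[C@H](C=O)[C@@H](OCc2ccc(OC)cc2)[C@@H]2OC(C)(C)O[C@H]12
F10 | step 7 | allyl 6,7-dideoxy-2,3-O-isopropylidene-4-O-(4-methoxybenzyl)-α-D-manno-hept-6-ynopyranoside | C=CCO[C@H]1O[C@H](C#C)[C@@H](OCc2ccc(OC)cc2)[C@@H]2OC(C)(C)O[C@H]12
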